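The data come from a simulation on assumed constants.

The number I started from was 40.0%, the base cover: the free base charged divided by twice the electrophile charged, which is the fraction of the electrophile that can couple before the balance of free nucleophile and free base together reaches zero. I wrote that balance for free base, the limiting reagent, charged at 80.0% of the electrophile. Each coupled electrophile takes two shares of it, one for the acid set free and one for the nucleophile that must be released from the protonated nucleophile. So, with the protic impurity left aside and while no acid stood free, free nucleophile and free base together equalled the base charged less twice what had coupled, and the charge of protonated nucleophile dropped out of the sum. Two amounts therefore stood against each other: the base charged and twice the electrophile charged.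

| setting | north-east | north | south-west | south | dusk | noon | winter | dawn |
|---|---|---|---|---|---|---|---|---|
| electrophile | 0.010 M | 0.010 M | 0.010 M | 0.020 M | 0.010 M (in portions, 3, over 6.0 h) | 0.010 M | 0.010 M (fed, over 6.0 h) | 0.010 M |
| free base | 8 mM | 8 mM | 8 mM | 8 mM | 8.00 mM | 8.00 mM (fed, over 6.0 h) | 8.00 mM | 8.00 mM (fed, over 6.0 h) |
| protonated nucleophile | 10 mM | 5 mM | 7.5 mM | 10 mM | 10.0 mM | 10.0 mM | 10.0 mM | 10.0 mM |
| protic impurity | 2 mM | 2 mM | 2 mM | 2 mM | 2.00 mM | 2.00 mM | 2.00 mM | 2.00 mM |
| temperature | 5 °C | 20 °C | 5 °C | 20 °C | 20 °C |  | 20 °C | 20 °C |
| remark | run made earlier | run made earlier | run made earlier | run made earlier | first portion at the start, last at 6.0 h | the addition at 0 °C, then warmed to 20 °C; the feed brings no volume worth counting | all else is in the flask from the start; the feed brings no volume worth counting | all else is in the flask from the start; the feed brings no volume worth counting |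
| time |  |  |  |  | 8.0 h | 8.0 h | 8.0 h | 8.0 h |

| run | time / h | target / % |
|---|---|---|
| north-east | 0.833 | 38 |
| north-east | 1.33 | 44 |
| north-east | 2.00 | 44 |
| north-east | 4.00 | 45 |
| north-east | 6.00 | 49 |
| north-east | 10.0 | 52 |
| north | 0.500 | 37 |
| north | 0.833 | 40 |
| north | 1.33 | 43 |
| north | 2.50 | 40 |
| north | 4.00 | 41 |
| north | 6.00 | 42 |
| south-west | 0.833 | 38 |
| south-west | 3.00 | 46 |
| south-west | 5.00 | 50 |
| south-west | 8.00 | 46 |
| south-west | 10.0 | 50 |
| south-west | 12.0 | 46 |
| south | 1.33 | 30 |
| south | 2.50 | 31 |
| south | 4.00 | 28 |
| south | 5.00 | 30 |
| south | 6.00 | 26 |

(readings scatter by 1.5 percentage points)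

- steps under discussion: electrophile + nucleophile -> acid set free + target; nucleophile + acid set free <-> protonated nucleophile; acid set free + free base <-> salt of the base; target <-> isomer of the product; acid set free + target -> side product; protic impurity + free base -> quenched reagent

- which flask leads in amount of target, in percent of the electrophile charged ("all alike" within 1.5 percentage points) (dusk / noon / winter / dawn / all alike)
- how much target is there at the end, in percent of the electrophile charged: dusk
- how much target is there at the end, in percent of the electrophile charged: noon
- how much target is there at the end, in percent of the electrophile charged: winter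
- how much target is there at the end, in percent of the electrophile charged: dawn

The readings agreed at first. At 0.833 h the north-east run, with 10 mM protonated nucleophile, read 38%, the south-west run, with 7.5 mM, read 38%, and the warmer north run, with 5 mM, read 40%. But the south run, whose cover was 20.0%, read 30% at 1.33 h, and the north-east run reached 52% at 10.0 h. So I took the cover as a knee and not a wall, past which coupling creeps on with acid standing free. Dusk, noon, winter and dawn shared one cover, and I expected each to end above it.

The forecast named noon as leader, with 38% for dusk, 46% for noon, 36% for winter and 42% for dawn, on the ground that “Slow electrophile feed or portions therefore leave base exposed to the impurity”. There it differed from my reckoning, for it put dusk and winter below the cover.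

The flasks gave 47.3% in dusk, 52.2% in noon, 48.7% in winter and 45.3% in dawn, so noon led, and each stood above the cover.

    electrophile + nucleophile → acid set free + target (k = 630 /M/h, Ea = 37.0 kJ/mol)
    nucleophile + acid set free ⇌ protonated nucleophile, settled at all times (K = 6770 /M, ΔH = −58.0 kJ/mol)
    acid set free + free base ⇌ salt of the base, settled at all times (K = 7.77 × 10⁵ /M, ΔH = −34.0 kJ/mol)
    target ⇌ isomer of the product (K = 0.705, k = 0.0356 /h, Ea = 95.0 kJ/mol, ΔH = −60.0 kJ/mol)
    acid set free + target → side product (k = 10.3 /M/h, Ea = 72.0 kJ/mol)
    protic impurity + free base → quenched reagent (k = 43.8 /M/h, Ea = 62.0 kJ/mol)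
    (constants at 20 °C)

In noon 58.4% of the electrophile had coupled, 18 percentage points past the cover, with free base at 0.0359% of its own charge. Noon stood 6.8 points over dawn through the passing of acid set free and target into side product, together with the pairing of acid and free base; taking away either left 0.32 points or 0.44 points. Dawn's neighbour with 0.0025 M electrophile had a cover of 160%. It ended with 0.0090% of its electrophile left and 79.8% target, and its side product stood at 3.61% against 11.7% in dawn.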